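**Retrosynthetic overview**
- Target ⇒ one-pot dehydration and cation–olefin cyclisation of a monocyclic ring A carbinol: closes ring B (C9–C10), places the 8,9-alkene, and sets C5 and C10 from C4.
- That carbinol ⇒ cross-metathesis (C8=C9) of a ring A carbinol carrying a 3-methylbut-3-enyl arm with (2E)-3-methylhepta-2,6-dienyl acetate, whose E-13 alkene comes from carboalumination of hex-1-en-5-yne.
- Ring A carbinol ⇒ Grignard addition (C5–C6) to methyl (1S)-1,3-dimethyl-2-oxocyclohexane-1-carboxylate.
- That β-keto ester ⇒ catalytic enantioselective one-carbon ring expansion of 2-methylcyclopentanone with methyl 2-diazopropanoate (ring A and the C4 quaternary centre).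
- Ring order: ring A first (five- to six-membered), ring B last.

Assumption: positions are quoted in labdane numbering (C4 = ester-bearing quaternary carbon, C5/C10 = ring fusion, C8=C9 = ring alkene), and methyl 2-diazopropanoate is treated as not purchasable and is made in step 1.

**Step 1**
Reactants: 1 L-alanine methyl ester hydrochloride
Product: 2 methyl 2-diazopropanoate
Conditions: NaOAc (1.0 equiv), isoamyl nitrite (1.2 equiv), CHCl3, reflux, 20 min; used as a titrated CH2Cl2 solution
Reagents that add atoms: isoamyl nitrite, CC(C)CCON=O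
Why: Diazotisation of a primary α-amino ester (N-nitrosation, tautomerisation, loss of water) gives the ester-stabilised diazo compound; the α-stereocentre is lost, so either enantiomer of alanine serves.

**Step 2**
Reactants: 2 methyl 2-diazopropanoate; 3 2-methylcyclopentanone (racemic)
Product: 4 methyl (1S)-1,3-dimethyl-2-oxocyclohexane-1-carboxylate (both C3 epimers, each 1S)
Conditions: Sc(OTf)3 (10 mol %), chiral N,N′-dioxide ligand (12 mol %; trimethylene-bridged bis[(S)-pipecolic acid N-oxide 2,6-diisopropylanilide], ligand enantiomer chosen to give 1S), 4 Å MS, CH2Cl2, −20 °C, slow addition of 2 (1.3 equiv), 24 h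
Reagents that add atoms: none
Why: Proposed new method: enantioselective, site-selective one-carbon ring expansion of a racemic α-branched cyclopentanone — the chiral trivalent-scandium N,N′-dioxide complex binds the ketone, the nucleophilic diazo carbon of 2 adds to the carbonyl through the one prochiral face left open by the ligand, and in the resulting oxido-diazonium adduct the unsubstituted ring CH2 (antiperiplanar to the C–N2 bond, the methyl-bearing carbon being turned away from the ester and the anilide wall) undergoes the 1,2-shift with loss of N2, which closes six-membered ring A and fixes the C4 quaternary centre (Me/CO2Me) as S under catalyst control from both enantiomers of 3 (the C10 methine epimers are erased in step 7), the hindered quaternary β-keto ester not homologating again; closest known reaction type: Lewis-acid-catalysed Tiffeneau–Demjanov-type homologation of symmetrical cycloalkanones with α-alkyl-α-diazo esters, including its scandium triflate/N,N′-dioxide enantioselective form, not yet shown for unsymmetrical racemic α-substituted ketones.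

**Step 3**
Reactants: 4 methyl (1S)-1,3-dimethyl-2-oxocyclohexane-1-carboxylate; 5 4-bromo-2-methylbut-1-ene
Product: 7 methyl (1S)-2-hydroxy-1,3-dimethyl-2-(3-methylbut-3-en-1-yl)cyclohexane-1-carboxylate (mixture at C2 and C3), via (3-methylbut-3-en-1-yl)magnesium bromide 6 (not isolated)
Conditions: 5 (1.6 equiv), Mg, THF, 35 °C; then 4 premixed with LaCl3·2LiCl (1.0 equiv), THF, −20 → 0 °C; sat. aq. NH4Cl
Reagents that add atoms: none
Why: Grignard 1,2-addition to the ketone, with LaCl3·2LiCl suppressing enolisation and reduction at the hindered carbonyl while the neopentyl ester is spared; the new carbinol centre and C3 form as mixtures that are erased in step 7.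

**Step 4**
Reactants: 8 hex-1-en-5-yne
Product: 11 (2E)-3-methylhepta-2,6-dien-1-ol, via alkenyl(dimethyl)alane 9 (not isolated), via lithium alkenylaluminate 10 (not isolated)
Conditions: AlMe3 (2.5 equiv), Cp2ZrCl2 (0.25 equiv), CH2Cl2, 0 °C → rt, 12 h; volatiles removed; hexane/THF, n-BuLi (1.05 equiv), −78 °C; (CH2O)n (4 equiv), −78 °C → rt; 1 M HCl
Reagents that add atoms: trimethylaluminium, C[Al](C)C; paraformaldehyde (reacts as formaldehyde), C=O
Why: Negishi zirconium-catalysed carboalumination adds Me–Al syn across the terminal alkyne (Me to the internal carbon), which fixes the E trisubstituted alkene, and the aluminate is hydroxymethylated with retention; the isolated terminal alkene does not react.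

**Step 5**
Reactants: 11 (2E)-3-methylhepta-2,6-dien-1-ol
Product: 12 (2E)-3-methylhepta-2,6-dien-1-yl acetate
Conditions: Ac2O (1.5 equiv), pyridine (2 equiv), DMAP (5 mol %), CH2Cl2, 0 °C → rt
Reagents that add atoms: acetic anhydride, CC(=O)OC(C)=O
Why: DMAP-catalysed O-acetylation of a primary allylic alcohol (nucleophilic acyl substitution).

**Step 6**
Reactants: 7 methyl (1S)-2-hydroxy-1,3-dimethyl-2-(3-methylbut-3-en-1-yl)cyclohexane-1-carboxylate; 12 (2E)-3-methylhepta-2,6-dien-1-yl acetate
Product: 13 methyl (1S)-2-[(3E,7E)-9-acetoxy-3,7-dimethylnona-3,7-dien-1-yl]-2-hydroxy-1,3-dimethylcyclohexane-1-carboxylate (7E fixed; 3E major, about 3:1 E/Z expected)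
Conditions: 12 (3 equiv), second-generation Hoveyda–Grubbs catalyst RuCl2(H2IMes)(=CH-C6H4-2-OiPr) (2 × 5 mol %), CH2Cl2 (0.2 M), 40 °C, argon sweep, 24 h
Reagents that add atoms: none
Why: Olefin cross-metathesis between a 1,1-disubstituted alkene (slow to homodimerise) and a terminal alkene in excess, driven by loss of ethene, gives the trisubstituted C8=C9 alkene, whose geometry disappears in step 7; the trisubstituted allylic-acetate alkene and the tertiary alcohol are inert to the ruthenium carbene.

**Step 7**
Reactants: 13 methyl (1S)-2-[(3E,7E)-9-acetoxy-3,7-dimethylnona-3,7-dien-1-yl]-2-hydroxy-1,3-dimethylcyclohexane-1-carboxylate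
Product: 15 methyl (1S,4aS,8aR)-5-[(3E)-5-acetoxy-3-methylpent-3-en-1-yl]-1,4a,6-trimethyl-1,2,3,4,4a,7,8,8a-octahydronaphthalene-1-carboxylate (CNP0206695.1), via ring-A cyclohexene 14 (not isolated)
Conditions: SOCl2 (1.5 equiv), pyridine (4 equiv), CH2Cl2, −40 → 0 °C, 1 h; then MeSO3H (10 equiv), −40 → −10 °C, 2 h; Et3N, aq. NaHCO3
Reagents that add atoms: none
Why: Dehydration followed by a Stork–Eschenmoser-type cation–olefin cyclisation — protonation of 14 at C5 gives the tertiary C10 cation, the side-chain alkene captures it 6-endo through a chair, and the C8 cation loses H9 to the thermodynamic tetrasubstituted alkene; C4 relays to C5 and C10 because closure occurs on the face that puts the angular methyl cis to the axial ester (smaller 1,3-diaxial partner, ester participation), the outcome known from classical cyclodehydrations to podocarpic-type 4-carboxylates, giving the trans-fused (5R,10S) ring fusion.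

**Compound list**
1 | L-alanine methyl ester hydrochloride | C[C@H](N)C(=O)OC.Cl | starting material
2 | methyl 2-diazopropanoate | COC(=O)C(C)=[N+]=[N-] | intermediate
3 | 2-methylcyclopentanone (racemic) | CC1CCCC1=O | starting material
4 | methyl (1S)-1,3-dimethyl-2-oxocyclohexane-1-carboxylate (C3 epimers) | COC(=O)[C@@]1(C)CCCC(C)C1=O | intermediate
5 | 4-bromo-2-methylbut-1-ene | CC(=C)CCBr | starting material
6 | (3-methylbut-3-en-1-yl)magnesium bromide | CC(=C)CC[Mg]Br | intermediate
7 | methyl (1S)-2-hydroxy-1,3-dimethyl-2-(3-methylbut-3-en-1-yl)cyclohexane-1-carboxylate (C2/C3 epimers) | COC(=O)[C@@]1(C)CCCC(C)C1(O)CCC(C)=C | intermediate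
8 | hex-1-en-5-yne | C=CCCC#C | starting material
9 | dimethyl[(1E)-2-methylhexa-1,5-dien-1-yl]alumane | C=CCC/C(C)=C/[Al](C)C | intermediate
10 | lithium butyl(dimethyl)[(1E)-2-methylhexa-1,5-dien-1-yl]aluminate | C=CCC/C(C)=C/[Al-](C)(C)CCCC.[Li+] | intermediate
11 | (2E)-3-methylhepta-2,6-dien-1-ol | C=CCC/C(C)=C/CO | intermediate
12 | (2E)-3-methylhepta-2,6-dien-1-yl acetate | C=CCC/C(C)=C/COC(C)=O | intermediate
13 | methyl (1S)-2-[(3E,7E)-9-acetoxy-3,7-dimethylnona-3,7-dien-1-yl]-2-hydroxy-1,3-dimethylcyclohexane-1-carboxylate (major 3E isomer shown) | COC(=O)[C@@]1(C)CCCC(C)C1(O)CC/C(C)=C/CC/C(C)=C/COC(C)=O | intermediate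
14 | methyl (1S)-2-[(3E,7E)-9-acetoxy-3,7-dimethylnona-3,7-dien-1-yl]-1,3-dimethylcyclohex-2-ene-1-carboxylate | COC(=O)[C@@]1(C)CCCC(C)=C1CC/C(C)=C/CC/C(C)=C/COC(C)=O | intermediate
15 | methyl (1S,4aS,8aR)-5-[(3E)-5-acetoxy-3-methylpent-3-en-1-yl]-1,4a,6-trimethyl-1,2,3,4,4a,7,8,8a-octahydronaphthalene-1-carboxylate (methyl 15-acetoxylabda-8,13E-dien-19-oate) | COC(=O)[C@@]1(C)CCC[C@]2(C)C(CC/C(C)=C/COC(C)=O)=C(C)CC[C@@H]12 | target

**Totals**
Total steps: 7. Longest linear sequence: 5 (steps 1, 2, 3, 6, 7).

**Three steps most likely to fail**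

Step 2 (the proposed new ring expansion). Possible failures are migration of the methyl-bearing carbon, glycidic-ester formation, or poor catalyst control over one enantiomer of 3. The fallback uses only known chemistry. No numbered compound other than the two reactants precedes this step, so the fallback starts afresh from commercial 2-methylcyclohexanone F1 and comes back at 4. F1 is C-acylated on its unsubstituted side (NaH, dimethyl carbonate, THF, reflux) to methyl 3-methyl-2-oxocyclohexane-1-carboxylate F2. Condensation with one enantiomer of tert-butyl valinate (cat. BF3·OEt2, benzene, reflux, water removed) gives the chiral enamino ester F3. LDA in toluene at −78 °C gives the chelated lithio-enamine F4, and MeI methylates it on the face dictated by the auxiliary to give the imine F5 (Koga-type chiral enamine alkylation; solvent or auxiliary antipode chosen for 1S). Mild acid hydrolysis (aq. AcOH/NaOAc) gives 4 and returns the auxiliary.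

Step 6 (cross-metathesis to a trisubstituted alkene on the valuable ring A fragment). Conversion of the 1,1-disubstituted alkene may be low and homodimer of 12 may dominate. The fallback sets out from 11, 5 and 4 and comes back at 13. Metathesis is moved to the two small achiral pieces: 11 with a large excess of volatile 5 (same ruthenium catalyst) gives (2E,6E)-9-bromo-3,7-dimethylnona-2,6-dien-1-ol F6. After O-deprotonation with MeMgBr, Mg insertion gives the bromomagnesium alkoxide Grignard reagent F7. LaCl3·2LiCl-mediated addition of F7 to 4 gives methyl (1S)-2-hydroxy-2-[(3E,7E)-9-hydroxy-3,7-dimethylnona-3,7-dien-1-yl]-1,3-dimethylcyclohexane-1-carboxylate F8. Ac2O/pyridine acetylates only the primary allylic hydroxyl and delivers 13.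

Step 7 (one-pot dehydration and cyclisation). Possible failures are incomplete migration of the alkene into the 8,9-position (7-ene and 8(17)-ene isomers), further cyclisation through the 13,14-alkene, lactone formation from the C19 ester, and imperfect relay from C4. The fallback sets out from 13 and comes back at 15, separating bond formation from olefin placement. Compound 14 is isolated after the SOCl2/pyridine dehydration. It is cyclised under kinetic control with the Lewis-acid-assisted Brønsted acid SnCl4·2-methoxyphenol (1:1) in CH2Cl2 at −78 °C, which stops at the bicycle and gives mainly methyl (1S,4aR,5S,8aR)-5-[(3E)-5-acetoxy-3-methylpent-3-en-1-yl]-1,4a-dimethyl-6-methylidenedecahydronaphthalene-1-carboxylate F9. A separate isomerisation (I2, 5 mol %, benzene, 50 °C) then moves the double bond into the tetrasubstituted 8,9-position to give 15; residual 7-ene is removed on AgNO3-impregnated silica.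

**Further compounds**
F1 | step 2 | 2-methylcyclohexanone | CC1CCCCC1=O
F2 | step 2 | methyl 3-methyl-2-oxocyclohexane-1-carboxylate | COC(=O)C1CCCC(C)C1=O
F3 | step 2 | methyl 2-[(1-tert-butoxy-3-methyl-1-oxobutan-2-yl)amino]-3-methylcyclohex-1-ene-1-carboxylate (the single-enantiomer auxiliary is drawn without its configuration throughout F3–F5) | COC(=O)C1=C(NC(C(C)C)C(=O)OC(C)(C)C)C(C)CCC1
F4 | step 2 | lithium salt of the N-deprotonated enamino ester F3 | COC(=O)C1=C([N-]C(C(C)C)C(=O)OC(C)(C)C)C(C)CCC1.[Li+]
F5 | step 2 | methyl (1S)-2-[(1-tert-butoxy-3-methyl-1-oxobutan-2-yl)imino]-1,3-dimethylcyclohexane-1-carboxylate | COC(=O)[C@@]1(C)CCCC(C)C1=NC(C(C)C)C(=O)OC(C)(C)C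
F6 | step 6 | (2E,6E)-9-bromo-3,7-dimethylnona-2,6-dien-1-ol | BrCC/C(C)=C/CC/C(C)=C/CO
F7 | step 6 | bromomagnesium (2E,6E)-9-(bromomagnesio)-3,7-dimethylnona-2,6-dien-1-olate | Br[Mg]CC/C(C)=C/CC/C(C)=C/CO[Mg]Br
F8 | step 6 | methyl (1S)-2-hydroxy-2-[(3E,7E)-9-hydroxy-3,7-dimethylnona-3,7-dien-1-yl]-1,3-dimethylcyclohexane-1-carboxylate | COC(=O)[C@@]1(C)CCCC(C)C1(O)CC/C(C)=C/CC/C(C)=C/CO
F9 | step 7 | methyl (1S,4aR,5S,8aR)-5-[(3E)-5-acetoxy-3-methylpent-3-en-1-yl]-1,4a-dimethyl-6-methylidenedecahydronaphthalene-1-carboxylate | COC(=O)[C@@]1(C)CCC[C@]2(C)[C@@H](CC/C(C)=C/COC(C)=O)C(=C)CC[C@@H]12
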